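**Plan**
- The retrosynthesis cuts the two interflavan bonds, first C4 (fisetinidol)–C6 (catechin ring A), then C4 (fisetinidol)–C8. This leaves (+)-catechin and two copies of one C15 electrophile, (+)-mollisacacidin, the flavan-3,4-diol of fisetinidol.
- Enabling feature: in the fisetinidol unit C4 is benzylic to ring A and para, through C4a, to the C7 hydroxyl, so a 4-OH leaves in dilute acid and a ring A para-quinone methide forms. Ring A of catechin is a phloroglucinol ring whose only CH carbons are C8 and C6.
- Forward: (+)-taxifolin is 5-deoxygenated to (+)-fustin (benzylation at O7, O3', O4'; 5-O-triflate; Pd(OAc)2-catalysed formate reduction; hydrogenolysis) and reduced to mollisacacidin. The C4 carbonyl is the helper: it masks the 5-OH by hydrogen bonding, activates the triflate and finally, as 4-OH, leaves as water.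
- The units are then joined without protecting groups: mollisacacidin with catechin at C8, then mollisacacidin with the 4→8 dimer at C6.
- Stereochemistry: C2 and C3 of all three units come from the chiral pool ((2R,3R)-taxifolin, (2R,3S)-catechin). Both C4 centres (4S, 4α) are set in the couplings by attack anti to the neighbouring 3-OH.

Key step: step 7

Assumption: the SMILES is read as (−)-fisetinidol-(4α→8)-(+)-catechin-(6→4α)-(−)-fisetinidol, with both fisetinidol units (2R,3S,4S) and the catechin unit (2R,3S).

Step 1
Reactants: 1 (+)-taxifolin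
Product: 2 7,3',4'-tri-O-benzyltaxifolin
Conditions: BnBr (3.05 equiv), K2CO3, DMF, 0 °C to rt, Ar
Reagents that add atoms: benzyl bromide, BrCc1ccccc1
Why: Williamson etherification in which the three acidic, unhindered phenols (O7, O3', O4') should react while the 5-OH, held in a hydrogen bond to the C4 carbonyl, and the non-acidic secondary 3-OH stay free; C2 and C3 are not touched.

Step 2
Reactants: 2 7,3',4'-tri-O-benzyltaxifolin
Product: 3 7,3',4'-tri-O-benzyltaxifolin 5-O-triflate
Conditions: PhNTf2 (1.3 equiv), K2CO3, DMF, rt
Reagents that add atoms: N-phenyl-bis(trifluoromethanesulfonimide), O=S(=O)(N(c1ccccc1)S(=O)(=O)C(F)(F)F)C(F)(F)F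
Why: Aryl triflate formation from the only remaining phenoxide with a mild triflyl donor, which should leave the secondary 3-OH alone because K2CO3 does not deprotonate it.

Step 3
Reactants: 3 7,3',4'-tri-O-benzyltaxifolin 5-O-triflate
Product: 4 7,3',4'-tri-O-benzylfustin
Conditions: Pd(OAc)2 (5 mol %), 1,3-bis(diphenylphosphino)propane, Et3N, HCO2H, DMF, 70 °C
Reagents that add atoms: none
Why: Palladium-catalysed formate reduction of an aryl triflate, in which oxidative addition of zerovalent palladium into the C5–O bond is helped by the ortho carbonyl and formate delivers hydride with loss of CO2; benzyl ethers, ketone and both stereocentres should survive.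

Step 4
Reactants: 4 7,3',4'-tri-O-benzylfustin
Product: 5 (+)-fustin
Conditions: H2 (1 atm), Pd/C, EtOAc/MeOH, rt, stopped after three equivalents of H2
Reagents that add atoms: none
Why: Hydrogenolysis of three benzyl ethers under neutral conditions, where the electron-rich aryl ketone (a vinylogous ester through O1 and O7) and the cyclic C2–O1 benzylic ether should be cleaved much more slowly.

Step 5
Reactants: 5 (+)-fustin
Product: 6 (+)-mollisacacidin
Conditions: NaBH4 (excess), EtOH, 0 °C to rt; AcOH to pH 6 at 0 °C
Reagents that add atoms: none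
Why: Hydride reduction of the ketone, in which axial delivery to the half-chair with 2-aryl and 3-OH equatorial should give mainly the equatorial 4-OH (3,4-trans, 4R); the C4 configuration is erased in the couplings in any case.

Step 6
Reactants: 6 (+)-mollisacacidin; 7 (+)-catechin
Product: 9 (−)-fisetinidol-(4α→8)-(+)-catechin, via ring A para-quinone methide 8 (not isolated)
Conditions: 0.1 M aq. HCl, rt, N2, dark, catechin in fourfold excess; EtOAc extraction; Sephadex LH-20 (EtOH), unreacted catechin recovered
Reagents that add atoms: none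
Why: Acid-catalysed flavan-3,4-diol/flavan-3-ol condensation (Friedel–Crafts alkylation through the quinone methide), in which the excess catechin should react once, through C8, the phloroglucinol carbon that flavan-3-ols use first, and from the face anti to the 3-OH to set the 4S centre.

Step 7
Reactants: 6 (+)-mollisacacidin; 9 (−)-fisetinidol-(4α→8)-(+)-catechin
Product: 10 (−)-fisetinidol-(4α→8)-[(−)-fisetinidol-(4α→6)]-(+)-catechin
Conditions: 0.1 M aq. HCl, rt, N2, dark, one equivalent of mollisacacidin added in portions; EtOAc extraction; Sephadex LH-20 (EtOH), then preparative C18 HPLC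
Reagents that add atoms: none
Why: Protonation of the benzylic 4-OH of a fresh portion of 6 and loss of water, pushed by the para C7 hydroxyl through ring A, regenerates in the flask the quinone methide 8 met in step 6 (in acid in equilibrium with its O-protonated form, the C4 benzylic cation), which is captured at C4 by C6 of the catechin ring A of 9, the one remaining CH of that phloroglucinol ring, after which proton loss restores both aromatic rings. The closest known reaction type is the biomimetic acid-catalysed condensation of a flavan-3,4-diol with a flavan-3-ol, a Friedel–Crafts alkylation that is formally a 1,6-addition of a phenol carbon to a para-quinone methide. No ring is closed. The new stereocentre C4 is controlled by the adjacent C3: with the 2-aryl and 3-OH groups equatorial on the half-chair of ring C, the arene should approach the planar C4 from the α face, anti to the 3-OH, which gives the 3,4-trans (4S) arrangement. The step needs site selectivity among the nucleophilic carbons, and the substrate secures it, because the threefold oxygenated catechin ring of 9 is far more electron-rich than the resorcinol-type rings A of the fisetinidol units and of 6, and its C8 is already substituted. Because the fisetinidol units carry no 5-OH, their interflavan bonds should not re-ionise in 0.1 M HCl, so the 4→8 bond of 9 should not be scrambled while the new bond forms.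

**Compound list**
1 | (+)-taxifolin, (2R,3R)-2-(3,4-dihydroxyphenyl)-3,5,7-trihydroxychroman-4-one | Oc1cc(O)c2c(c1)O[C@H](c1ccc(O)c(O)c1)[C@@H](O)C2=O | starting material
2 | 7,3',4'-tri-O-benzyltaxifolin, (2R,3R)-7-benzyloxy-2-[3,4-bis(benzyloxy)phenyl]-3,5-dihydroxychroman-4-one | c1ccccc1COc1cc(O)c2c(c1)O[C@H](c1ccc(OCc3ccccc3)c(OCc3ccccc3)c1)[C@@H](O)C2=O | intermediate
3 | 7,3',4'-tri-O-benzyltaxifolin 5-O-triflate, (2R,3R)-7-benzyloxy-2-[3,4-bis(benzyloxy)phenyl]-3-hydroxy-4-oxochroman-5-yl trifluoromethanesulfonate | c1ccccc1COc1cc(OS(=O)(=O)C(F)(F)F)c2c(c1)O[C@H](c1ccc(OCc3ccccc3)c(OCc3ccccc3)c1)[C@@H](O)C2=O | intermediate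
4 | 7,3',4'-tri-O-benzylfustin, (2R,3R)-7-benzyloxy-2-[3,4-bis(benzyloxy)phenyl]-3-hydroxychroman-4-one | c1ccccc1COc1ccc2c(c1)O[C@H](c1ccc(OCc3ccccc3)c(OCc3ccccc3)c1)[C@@H](O)C2=O | intermediate
5 | (+)-fustin, (2R,3R)-2-(3,4-dihydroxyphenyl)-3,7-dihydroxychroman-4-one | Oc1ccc2c(c1)O[C@H](c1ccc(O)c(O)c1)[C@@H](O)C2=O | intermediate
6 | (+)-mollisacacidin, (2R,3S,4R)-2-(3,4-dihydroxyphenyl)chromane-3,4,7-triol | Oc1ccc2c(c1)O[C@H](c1ccc(O)c(O)c1)[C@@H](O)[C@@H]2O | intermediate
7 | (+)-catechin, (2R,3S)-2-(3,4-dihydroxyphenyl)chromane-3,5,7-triol | Oc1cc(O)c2c(c1)O[C@H](c1ccc(O)c(O)c1)[C@@H](O)C2 | starting material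
8 | ring A para-quinone methide of fisetinidol, (2R,3S)-2-(3,4-dihydroxyphenyl)-3-hydroxy-2,3-dihydro-7H-chromen-7-one | O=C1C=CC2=C[C@H](O)[C@@H](c3ccc(O)c(O)c3)OC2=C1 | intermediate
9 | (−)-fisetinidol-(4α→8)-(+)-catechin; fisetinidol unit (2R,3S,4S), catechin unit (2R,3S) | c1c(O)c2c(c([C@@H]3c4ccc(O)cc4O[C@H](c4ccc(O)c(O)c4)[C@H]3O)c1O)O[C@H](c1ccc(O)c(O)c1)[C@@H](O)C2 | intermediate
10 | (−)-fisetinidol-(4α→8)-[(−)-fisetinidol-(4α→6)]-(+)-catechin; both fisetinidol units (2R,3S,4S), catechin unit (2R,3S) | Oc1ccc2c(c1)O[C@H](c1ccc(O)c(O)c1)[C@@H](O)[C@@H]2c1c(O)c2c(c([C@@H]3c4ccc(O)cc4O[C@H](c4ccc(O)c(O)c4)[C@H]3O)c1O)O[C@H](c1ccc(O)c(O)c1)[C@@H](O)C2 | target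

Total step count: 7
Longest linear sequence: 7 (steps 1 to 7; compound 6 feeds both step 6 and step 7)

**Steps most likely to fail**

1. Step 7. The planar quinone methide may be attacked on the β face as well, giving the 3,4-cis epimer. The product may also be alkylated again on a resorcinol-type ring A, and 6 may condense with itself, so material is lost and the separation becomes hard. Fallback: the fallback sets out from 6 and comes back at 10. Compound 6 is treated with benzyl mercaptan in AcOH at rt, which should capture the same electrophile as the thioether 4α-benzylsulfanylfisetinidol F1 (either C4 epimer serves). F1 and 9 are then combined with AgBF4 in THF at 0 °C. The thiophilic AgBF4 releases the C4 electrophile under aprotic, non-acidic conditions at low temperature and at a rate set by its addition, which should sharpen the anti attack and suppress over-alkylation.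

2. Step 6. Alkylation may leak to C6 of catechin, a second unit may add to the first product, and facial selectivity at C4 may be incomplete. Fallback: the fallback sets out from 4 and 7 and comes back at 9, and it replaces the free-phenol condensation by a protected, Lewis acid route. Compound 4 is reduced with NaBH4 in THF/EtOH to 7,3',4'-tri-O-benzylmollisacacidin F2. Compound 7 is benzylated (BnBr, K2CO3, DMF) to 5,7,3',4'-tetra-O-benzylcatechin F3. F2 and an excess of F3 are coupled with TiCl4 in CH2Cl2 at −40 to 0 °C, where the 5-O-benzyl group shields C6 and the low temperature should favour anti attack, to give the hepta-O-benzyl ether of the 4α→8 dimer F4. Hydrogenolysis (H2, Pd(OH)2/C, THF/MeOH) then gives 9.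

3. Step 2. Sulfonylation of the hydrogen-bonded 5-OH may stall, and the hindered, carbonyl-activated triflate may suffer S–O cleavage by base or formate in step 3 before palladium inserts, returning 2. Fallback: the fallback sets out from 2 and comes back at 5, using a Musliner–Gates deoxygenation in place of the triflate. Compound 2 is O-arylated with 5-chloro-1-phenyl-1H-tetrazole (K2CO3, acetone, reflux) to the hydrolytically robust 7,3',4'-tri-O-benzyltaxifolin 5-O-(1-phenyl-1H-tetrazol-5-yl) ether F5. Hydrogenolysis (H2, Pd/C, EtOAc/EtOH, 40 °C) should then cleave the aryl C5–O bond and the three benzyl ethers in one operation, giving 5 directly.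

**Further compounds**
F1 | step 7 | 4α-benzylsulfanylfisetinidol, (2R,3R,4R)-4-(benzylsulfanyl)-2-(3,4-dihydroxyphenyl)chromane-3,7-diol | Oc1ccc2c(c1)O[C@H](c1ccc(O)c(O)c1)[C@@H](O)[C@@H]2SCc1ccccc1
F2 | step 6 | 7,3',4'-tri-O-benzylmollisacacidin, (2R,3S,4R)-7-benzyloxy-2-[3,4-bis(benzyloxy)phenyl]chromane-3,4-diol | c1ccccc1COc1ccc2c(c1)O[C@H](c1ccc(OCc3ccccc3)c(OCc3ccccc3)c1)[C@@H](O)[C@@H]2O
F3 | step 6 | 5,7,3',4'-tetra-O-benzylcatechin, (2R,3S)-5,7-bis(benzyloxy)-2-[3,4-bis(benzyloxy)phenyl]chroman-3-ol | c1ccccc1COc1cc(OCc3ccccc3)c2c(c1)O[C@H](c1ccc(OCc3ccccc3)c(OCc3ccccc3)c1)[C@@H](O)C2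
F4 | step 6 | hepta-O-benzyl ether of 9, 7,3',4'-tri-O-benzylfisetinidol-(4α→8)-5,7,3',4'-tetra-O-benzylcatechin | c1c(OCc5ccccc5)c2c(c([C@@H]3c4ccc(OCc5ccccc5)cc4O[C@H](c4ccc(OCc5ccccc5)c(OCc5ccccc5)c4)[C@H]3O)c1OCc5ccccc5)O[C@H](c1ccc(OCc5ccccc5)c(OCc5ccccc5)c1)[C@@H](O)C2
F5 | step 2 | 7,3',4'-tri-O-benzyltaxifolin 5-O-(1-phenyl-1H-tetrazol-5-yl) ether, (2R,3R) | c1ccccc1COc1cc(Oc3nnnn3-c3ccccc3)c2c(c1)O[C@H](c1ccc(OCc3ccccc3)c(OCc3ccccc3)c1)[C@@H](O)C2=O
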